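The readings were generated by integration with made-up constants; scatter was added.

Z is what I counted: how much was made per day over about the first day, as a fraction of the flask's X charge.

the same everywhere: J 0.10 mM

| flask | X | G | remark |
|---|---|---|---|
| north-west | 0.025 M | 0.060 M | run made earlier |
| north-east | 0.038 M | 0.060 M | run made earlier |
| south | 0.050 M | 0.030 M | run made earlier |
| flask | 0.050 M | 0.0600 M |  |

| run | time / d | Z / % | X / % |
|---|---|---|---|
| north-west | 0.417 | 24 | 73 |
| north-west | 1.25 | 56 | 43 |
| north-west | 2.00 | 70 | 31 |
| north-west | 3.00 | 83 | 11 |
| north-west | 5.00 | 98 | 0 |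
| north-west | 6.00 | 99 | 0 |
| north-east | 1.04 | 38 | 65 |
| north-east | 2.08 | 50 | 47 |
| north-east | 3.00 | 64 | 37 |
| north-east | 4.00 | 71 | 31 |
| north-east | 5.00 | 79 | 21 |
| north-east | 6.00 | 82 | 15 |
| south | 0.500 | 14 | 88 |
| south | 0.833 | 18 | 84 |
| south | 1.67 | 27 | 75 |
| south | 3.00 | 34 | 69 |
| south | 6.00 | 36 | 59 |

(standard deviation of a reading: 2 percentage points)
- apparent order in G when 10 % of the X are converted (percent change of the rate of making Z for one percent more G charged)


1. I turned the question round. An order of 1 in G, held across the doubling, needs the rate of making Z to double when the G charged doubles. An order of 0 needs it unchanged.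

2. The south run has the flask's X and half its G. No run holds the flask's pair, so I built the flask's rate from the other runs.

3. The north-west run made 0.224 /d up to 1.25 d. The north-east run made 0.278 /d up to 1.04 d. Both had the same G, so the order in X read 0.513.

4. Scaled to the flask's X, the north-west rate became 0.320 /d. The south run, midway between its readings at 0.833 d and 1.67 d, gave 0.180 /d.

5. Their ratio is 1.78: the doubling gain, the factor by which the early rate of making Z rises when the G charged doubles at fixed X. So I read a mean order of 0.830 between the south run's G and the flask's G. It is a reading with the scatter of 2 percentage points, and a mean over the first day, not a rate at 10 %.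

6. The forecast gave 1.1, above my reading, holding that “the order in current G is about 1”.

The flask gives 0.70.

    G + J → E (k = 583 /M/h)
    X + E → D (k = 819 /M/h)
    D ⇌ Q (K = 0.772, k = 891 /h)
    Q ⇌ J + Z (K = 0.0334 M, k = 462 /h)
    2 Q ⇌ L, settled at all times (K = 1.10 × 10⁶ /M)

The flask's order of 0.70 stands below the 0.830 that my doubling gain of 1.78 gave. In the flask a J takes up G at 840 /d as charged, slower than a Q gives J + Z, at 11000 /d. In the flask L, an off-cycle store and not a resting state, holds 48.2 % of the catalyst at 10 % conversion, reached after 0.222 d, and 74.3 % after 6.00 d, each L counted as the two catalyst units it holds.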